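The synthesis rests on cutting the pyranone ring (O1, C2, C3, C4, C4a, C8a) at O1–C2 and C3–C4: O1–C8a–C4a–C4 of ring A is read as an ortho-quinone methide and C2–C3 as the vinyl group of a guaiacyl styrene. A chiral Brønsted acid ionises a hexasubstituted salicylaldehyde dimethyl acetal; the methoxy ortho-quinone methide adds the styrene, which closes the ring, forms both bonds and sets C2 (S) in one operation and leaves C4 as a methyl ether one oxidation level below the ketone. The acetal carries the free C8a hydroxyl beside the prenyl group and MOM ethers on the C5 and C7 oxygens and on the hydroxyethyl chain.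

Key step: step 11

Remark: which antipode of the acid catalyst leads to the 2S product cannot be predicted with confidence; one calibration run would settle the choice.

Abbreviations: MOM = methoxymethyl; PPTS = pyridinium p-toluenesulfonate; TRIP = 3,3'-bis(2,4,6-triisopropylphenyl)-1,1'-binaphthyl-2,2'-diyl hydrogen phosphate.

Step 1
Reactants: 1 resorcinol
Product: 2 1,3-bis(methoxymethoxy)benzene
Conditions: NaH, MOMCl, DMF, 0 °C to rt
Reagents that add atoms: chloromethyl methyl ether (MOMCl), COCCl
Why: Double Williamson etherification of the two phenoxides with the reactive α-chloro ether should be clean, and the MOM groups then serve as cooperating directing groups and as acid-labile protection to the end.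

Step 2
Reactants: 2 1,3-bis(methoxymethoxy)benzene; 3 ethylene oxide
Product: 5 2-[2,6-bis(methoxymethoxy)phenyl]ethanol, via aryllithium 4 (not isolated)
Conditions: n-BuLi, THF, 0 °C to rt; then ethylene oxide, 0 °C to rt; H2O
Reagents that add atoms: none
Why: Directed ortho-metalation: both MOM oxygens coordinate lithium and acidify the C–H between them, so only C2 should be lithiated, and the aryllithium opens ethylene oxide by SN2 attack to give the 2-arylethanol.

Step 3
Reactants: 5 2-[2,6-bis(methoxymethoxy)phenyl]ethanol
Product: 6 1,3-bis(methoxymethoxy)-2-[2-(methoxymethoxy)ethyl]benzene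
Conditions: NaH, MOMCl, THF, 0 °C to rt
Reagents that add atoms: chloromethyl methyl ether (MOMCl), COCCl
Why: Williamson etherification of the primary alkoxide gives a MOM ether that should survive every later step and fall together with the phenolic MOM groups in the last step.

Step 4
Reactants: 6 1,3-bis(methoxymethoxy)-2-[2-(methoxymethoxy)ethyl]benzene
Product: 8 3,5-bis(methoxymethoxy)-4-[2-(methoxymethoxy)ethyl]phenol, via arylboronate 7 (not isolated)
Conditions: [Ir(OMe)(cod)]2 (1.5 mol%), 4,4'-di-tert-butyl-2,2'-bipyridine (3 mol%), B2pin2, THF, 80 °C; then NaOH aq., H2O2, 0 °C to rt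
Reagents that add atoms: bis(pinacolato)diboron, CC1(C)OB(OC1(C)C)B1OC(C)(C)C(C)(C)O1 (boron ester of 7 only); hydrogen peroxide, OO
Why: Iridium-catalysed C–H borylation (Hartwig–Miyaura type) is governed by sterics and should take the only ring C–H without an ortho substituent, the one para to the side chain, and alkaline peroxide then turns the C–B bond into the phenol whose oxygen becomes O1.

Step 5
Reactants: 9 2-methylbut-3-en-2-ol
Product: 10 tert-butyl 2-methylbut-3-en-2-yl carbonate
Conditions: n-BuLi, THF, 0 °C; then Boc2O, 0 °C to rt; H2O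
Reagents that add atoms: di-tert-butyl dicarbonate (Boc2O), CC(C)(C)OC(=O)OC(=O)OC(C)(C)C
Why: Acylation of the lithium alkoxide of the tertiary allylic alcohol with Boc2O gives the mixed carbonate, a standard precursor of the 1,1-dimethylallyl palladium complex.

Step 6
Reactants: 8 3,5-bis(methoxymethoxy)-4-[2-(methoxymethoxy)ethyl]phenol; 10 tert-butyl 2-methylbut-3-en-2-yl carbonate
Product: 11 1,3-bis(methoxymethoxy)-2-[2-(methoxymethoxy)ethyl]-5-[(2-methylbut-3-en-2-yl)oxy]benzene
Conditions: Pd(PPh3)4 (3 mol%), THF, 0 °C to rt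
Reagents that add atoms: none
Why: Tsuji–Trost O-allylation: zerovalent palladium ionises the carbonate with loss of CO2 and tert-butoxide, and under kinetic control at low temperature the phenoxide should attack the more substituted allyl terminus to give the tertiary aryl ether.

Step 7
Reactants: 11 1,3-bis(methoxymethoxy)-2-[2-(methoxymethoxy)ethyl]-5-[(2-methylbut-3-en-2-yl)oxy]benzene
Product: 12 3,5-bis(methoxymethoxy)-4-[2-(methoxymethoxy)ethyl]-2-(3-methylbut-2-en-1-yl)phenol
Conditions: toluene, 110 °C
Reagents that add atoms: none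
Why: Aromatic Claisen rearrangement: the [3,3] shift transposes the allyl unit onto one of the two equivalent ortho carbons (the para carbon is blocked) and rearomatisation leaves the linear prenyl group beside the freed phenol.

Step 8
Reactants: 12 3,5-bis(methoxymethoxy)-4-[2-(methoxymethoxy)ethyl]-2-(3-methylbut-2-en-1-yl)phenol; 13 paraformaldehyde
Product: 15 2-hydroxy-4,6-bis(methoxymethoxy)-5-[2-(methoxymethoxy)ethyl]-3-(3-methylbut-2-en-1-yl)benzaldehyde, via hydroxymethylphenol 14 (not isolated)
Conditions: MgCl2, Et3N, MeCN, 80 °C; citric acid aq.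
Reagents that add atoms: none
Why: Casnati–Skattebøl ortho-formylation: the magnesium phenoxide delivers formaldehyde to the single remaining ring C–H, which is ortho to the phenol, and a second formaldehyde oxidises the hydroxymethyl group by hydride transfer, under basic conditions that leave the MOM ethers and the prenyl group alone.

Step 9
Reactants: 15 2-hydroxy-4,6-bis(methoxymethoxy)-5-[2-(methoxymethoxy)ethyl]-3-(3-methylbut-2-en-1-yl)benzaldehyde
Product: 16 2-(dimethoxymethyl)-3,5-bis(methoxymethoxy)-4-[2-(methoxymethoxy)ethyl]-6-(3-methylbut-2-en-1-yl)phenol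
Conditions: HC(OMe)3, MeOH, PPTS (5 mol%), rt; then Et3N, evaporate, use crude
Reagents that add atoms: trimethyl orthoformate, COC(OC)OC
Why: Acid-catalysed acetalisation driven by the orthoformate, with an acid too weak to cleave MOM ethers or to add the phenol to the prenyl alkene; the hydroxy acetal is labile and is carried on without chromatography.

Step 10
Reactants: 17 2-methoxy-4-vinylphenol
Product: 18 4-ethenyl-2-methoxy-1-(methoxymethoxy)benzene
Conditions: NaH, MOMCl, THF, 0 °C
Reagents that add atoms: chloromethyl methyl ether (MOMCl), COCCl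
Why: Williamson etherification of the phenoxide; MOM is chosen for ring B so that one acidic step frees all four hydroxyl groups at the end and no basic fluoride ever meets the flavanone.

Step 11
Reactants: 16 2-(dimethoxymethyl)-3,5-bis(methoxymethoxy)-4-[2-(methoxymethoxy)ethyl]-6-(3-methylbut-2-en-1-yl)phenol; 18 4-ethenyl-2-methoxy-1-(methoxymethoxy)benzene
Product: 20 (2S)-4-methoxy-2-[3-methoxy-4-(methoxymethoxy)phenyl]-5,7-bis(methoxymethoxy)-6-[2-(methoxymethoxy)ethyl]-8-(3-methylbut-2-en-1-yl)chromane (C4 epimers), via methoxy ortho-quinone methide 19 (not isolated)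
Conditions: TRIP (10 mol%; a single enantiomer, whichever gives the 2S product), 18 (2 equiv), 3 Å MS, toluene, −20 °C
Reagents that add atoms: none
Why: Proposed new method: the chiral phosphoric acid protonates one acetal oxygen of 16, methanol leaves, and the 2-hydroxybenzyl oxocarbenium ion, equivalent to the methoxy ortho-quinone methide 19 hydrogen-bonded to the acid, is held as a contact ion pair with the chiral phosphate while the CH2 terminus of styrene 18 bonds to C4 and the phenol oxygen O1 captures the developing benzylic cation at C2. The closest known reactions are the achiral acid-promoted hetero-[4+2] addition of salicylaldehyde-acetal-derived alkoxy ortho-quinone methides to styrenes, which gives 4-alkoxyflavans, and chiral phosphoric acid-controlled [4+2] reactions of ortho-quinone methides; what is new is asking the chiral anion to steer a styrene that has no hydrogen-bonding handle onto a hexasubstituted partner. The pyran ring closes in the sense of an inverse-electron-demand hetero-Diels–Alder reaction, concerted but asynchronous or, if stepwise, by 6-exo-trig capture of the para-alkoxybenzylic cation by O1. C2 is set by which face of the styrene is exposed inside the ion pair, that is by the 3,3'-aryl walls of the catalyst, whereas C4 forms as a mixture and is erased in step 13. Regiochemistry (aryl at C2) follows the polarity of the styrene and its para MOM-oxy donor, the C5 and C7 oxygens stabilise the cation so that a mild acid suffices and the prenyl alkene, the MOM acetals and the product are spared, and only the free C8a hydroxyl can close the ring because the C5 oxygen is capped.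

Step 12
Reactants: 20 (2S)-4-methoxy-2-[3-methoxy-4-(methoxymethoxy)phenyl]-5,7-bis(methoxymethoxy)-6-[2-(methoxymethoxy)ethyl]-8-(3-methylbut-2-en-1-yl)chromane (C4 epimers)
Product: 21 (2S)-2-[3-methoxy-4-(methoxymethoxy)phenyl]-5,7-bis(methoxymethoxy)-6-[2-(methoxymethoxy)ethyl]-8-(3-methylbut-2-en-1-yl)chroman-4-ol (C4 epimers)
Conditions: PPTS (20 mol%), acetone/H2O 4:1, rt to 40 °C
Reagents that add atoms: water, O
Why: SN1 solvolysis: the C4 methyl ether sits on a benzylic carbon flanked by three ring oxygens (ortho, ortho and para), should ionise under weak acid and be captured by the large excess of water, while the MOM ethers need much stronger acid and C2 is not involved.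

Step 13
Reactants: 21 (2S)-2-[3-methoxy-4-(methoxymethoxy)phenyl]-5,7-bis(methoxymethoxy)-6-[2-(methoxymethoxy)ethyl]-8-(3-methylbut-2-en-1-yl)chroman-4-ol (C4 epimers)
Product: 22 (2S)-2-[3-methoxy-4-(methoxymethoxy)phenyl]-5,7-bis(methoxymethoxy)-6-[2-(methoxymethoxy)ethyl]-8-(3-methylbut-2-en-1-yl)chroman-4-one
Conditions: Dess–Martin periodinane, pyridine, CH2Cl2, 0 °C to rt
Reagents that add atoms: none
Why: Dess–Martin oxidation of the secondary benzylic alcohol (both C4 epimers converge on the ketone) under pyridine-buffered, non-basic conditions that should neither ionise C4 nor open the flavanone by retro-oxa-Michael reaction, so C2 stays S.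

Step 14
Reactants: 22 (2S)-2-[3-methoxy-4-(methoxymethoxy)phenyl]-5,7-bis(methoxymethoxy)-6-[2-(methoxymethoxy)ethyl]-8-(3-methylbut-2-en-1-yl)chroman-4-one
Product: 23 laxiflorin
Conditions: 3 M HCl aq./MeOH, 45 °C
Reagents that add atoms: none
Why: Acid-catalysed acetal exchange with methanol removes the three aryl and the one alkyl MOM groups, flavanones do not ring-open under acid so C2 should be retained, and the moderate temperature limits addition of the C7 hydroxyl to the prenyl alkene.

Compound list

1 | resorcinol | Oc1cccc(O)c1 | starting material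
2 | 1,3-bis(methoxymethoxy)benzene | COCOc1cccc(OCOC)c1 | intermediate
3 | ethylene oxide | C1CO1 | starting material
4 | [2,6-bis(methoxymethoxy)phenyl]lithium (not isolated) | [Li]c1c(OCOC)cccc1OCOC | intermediate
5 | 2-[2,6-bis(methoxymethoxy)phenyl]ethanol | OCCc1c(OCOC)cccc1OCOC | intermediate
6 | 1,3-bis(methoxymethoxy)-2-[2-(methoxymethoxy)ethyl]benzene | COCOCCc1c(OCOC)cccc1OCOC | intermediate
7 | 2-{3,5-bis(methoxymethoxy)-4-[2-(methoxymethoxy)ethyl]phenyl}-4,4,5,5-tetramethyl-1,3,2-dioxaborolane (not isolated) | COCOCCc1c(OCOC)cc(cc1OCOC)B1OC(C)(C)C(C)(C)O1 | intermediate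
8 | 3,5-bis(methoxymethoxy)-4-[2-(methoxymethoxy)ethyl]phenol | COCOCCc1c(OCOC)cc(O)cc1OCOC | intermediate
9 | 2-methylbut-3-en-2-ol | C=CC(C)(C)O | starting material
10 | tert-butyl 2-methylbut-3-en-2-yl carbonate | C=CC(C)(C)OC(=O)OC(C)(C)C | intermediate
11 | 1,3-bis(methoxymethoxy)-2-[2-(methoxymethoxy)ethyl]-5-[(2-methylbut-3-en-2-yl)oxy]benzene | C=CC(C)(C)Oc1cc(OCOC)c(CCOCOC)c(OCOC)c1 | intermediate
12 | 3,5-bis(methoxymethoxy)-4-[2-(methoxymethoxy)ethyl]-2-(3-methylbut-2-en-1-yl)phenol | COCOCCc1c(OCOC)cc(O)c(CC=C(C)C)c1OCOC | intermediate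
13 | paraformaldehyde (formaldehyde source) | C=O | starting material
14 | 2-(hydroxymethyl)-3,5-bis(methoxymethoxy)-4-[2-(methoxymethoxy)ethyl]-6-(3-methylbut-2-en-1-yl)phenol (not isolated) | OCc1c(O)c(CC=C(C)C)c(OCOC)c(CCOCOC)c1OCOC | intermediate
15 | 2-hydroxy-4,6-bis(methoxymethoxy)-5-[2-(methoxymethoxy)ethyl]-3-(3-methylbut-2-en-1-yl)benzaldehyde | O=Cc1c(O)c(CC=C(C)C)c(OCOC)c(CCOCOC)c1OCOC | intermediate
16 | 2-(dimethoxymethyl)-3,5-bis(methoxymethoxy)-4-[2-(methoxymethoxy)ethyl]-6-(3-methylbut-2-en-1-yl)phenol (the salicylaldehyde dimethyl acetal) | COC(OC)c1c(O)c(CC=C(C)C)c(OCOC)c(CCOCOC)c1OCOC | intermediate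
17 | 2-methoxy-4-vinylphenol | C=Cc1ccc(O)c(OC)c1 | starting material
18 | 4-ethenyl-2-methoxy-1-(methoxymethoxy)benzene | C=Cc1ccc(OCOC)c(OC)c1 | intermediate
19 | 6-(methoxymethylidene)-3,5-bis(methoxymethoxy)-4-[2-(methoxymethoxy)ethyl]-2-(3-methylbut-2-en-1-yl)cyclohexa-2,4-dien-1-one (methoxy ortho-quinone methide, not isolated) | COC=C1C(=O)C(CC=C(C)C)=C(OCOC)C(CCOCOC)=C1OCOC | intermediate
20 | (2S)-4-methoxy-2-[3-methoxy-4-(methoxymethoxy)phenyl]-5,7-bis(methoxymethoxy)-6-[2-(methoxymethoxy)ethyl]-8-(3-methylbut-2-en-1-yl)chromane, C4 epimers | COc1cc([C@@H]2CC(OC)c3c(OCOC)c(CCOCOC)c(OCOC)c(CC=C(C)C)c3O2)ccc1OCOC | intermediate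
21 | (2S)-2-[3-methoxy-4-(methoxymethoxy)phenyl]-5,7-bis(methoxymethoxy)-6-[2-(methoxymethoxy)ethyl]-8-(3-methylbut-2-en-1-yl)chroman-4-ol, C4 epimers | COc1cc([C@@H]2CC(O)c3c(OCOC)c(CCOCOC)c(OCOC)c(CC=C(C)C)c3O2)ccc1OCOC | intermediate
22 | (2S)-2-[3-methoxy-4-(methoxymethoxy)phenyl]-5,7-bis(methoxymethoxy)-6-[2-(methoxymethoxy)ethyl]-8-(3-methylbut-2-en-1-yl)chroman-4-one | COc1cc([C@@H]2CC(=O)c3c(OCOC)c(CCOCOC)c(OCOC)c(CC=C(C)C)c3O2)ccc1OCOC | intermediate
23 | laxiflorin, (2S)-5,7-dihydroxy-6-(2-hydroxyethyl)-2-(4-hydroxy-3-methoxyphenyl)-8-(3-methylbut-2-en-1-yl)chroman-4-one | COc1cc([C@@H]2CC(=O)c3c(O)c(CCO)c(O)c(CC=C(C)C)c3O2)ccc1O | target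

Total step count: 14.
Longest linear sequence: 12 steps (steps 1–4, 6–9 and 11–14, from resorcinol); steps 5 and 10 are side branches.

Steps most likely to fail

1. Step 11. The styrene has no hydrogen-bonding group, so the chiral anion may discriminate its two faces poorly and give low enantiomeric purity at C2; the highly stabilised ion pair may also react sluggishly. Fallback, known chemistry only, setting out from 16 and 18 and returning at 22: the cycloaddition would be run with an achiral acid (diphenyl phosphate, CH2Cl2, 0 °C, or Sc(OTf)3 if that is too weak) to give the racemic 4-methoxyflavan F1. Hydrolysis as in step 12 should give the racemic flavan-4-ol F2, and Dess–Martin oxidation as in step 13 the racemic flavanone F3. Kinetic resolution by asymmetric transfer hydrogenation (RuCl[(R,R)-TsDPEN](p-cymene), HCO2H/Et3N 5:2, EtOAc, rt, stopped near half conversion) should then reduce the 2R ketone to the cis-(2R,4R)-flavan-4-ol F4. The catalyst antipode is the one expected from the usual aryl-ketone model. The 2S ketone is left unreduced; it is 22 and is separated by chromatography.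

2. Step 12. The C4 cation may lose the C3 proton (E1) to give the flav-3-ene, or the exchange of methoxide for hydroxide may stall at equilibrium. Fallback, setting out from 20 and returning at 22: C4 would be oxidised directly with DDQ (1.1 equiv) in CH2Cl2/pH 7 phosphate buffer at 0 °C. Hydride abstraction should occur at the α-methoxy C4–H, the most hydridic position because it is flanked by three ring oxygens; water then adds and methanol is lost to give the ketone. The prenyl CH2 is a competing site, which is why this is not the main route. This fallback passes through no new compound (F0) and skips 21.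

3. Step 14. In warm protic acid the freed C7 hydroxyl may add to the prenyl alkene to close a dimethylchroman ring, and the aliphatic MOM ether may cleave too slowly. Fallback, setting out from 22 and returning at 23: protic solvolysis would be replaced by silyl triflate acetal exchange. TMSOTf and 2,2'-bipyridyl in MeCN at 0 °C should convert the three aryl MOM ethers into aryl trimethylsilyl ethers and the alkyl MOM ether into its N-(alkoxymethyl)bipyridinium triflate, the tris(trimethylsilyl) ether bipyridinium salt F5. Adding water at rt should then hydrolyse all four groups under near-neutral conditions to give 23.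

Further compounds

F1 | step 11 | racemic 4-methoxy-2-[3-methoxy-4-(methoxymethoxy)phenyl]-5,7-bis(methoxymethoxy)-6-[2-(methoxymethoxy)ethyl]-8-(3-methylbut-2-en-1-yl)chromane | COc1cc(C2CC(OC)c3c(OCOC)c(CCOCOC)c(OCOC)c(CC=C(C)C)c3O2)ccc1OCOC
F2 | step 11 | racemic 2-[3-methoxy-4-(methoxymethoxy)phenyl]-5,7-bis(methoxymethoxy)-6-[2-(methoxymethoxy)ethyl]-8-(3-methylbut-2-en-1-yl)chroman-4-ol | COc1cc(C2CC(O)c3c(OCOC)c(CCOCOC)c(OCOC)c(CC=C(C)C)c3O2)ccc1OCOC
F3 | step 11 | racemic 2-[3-methoxy-4-(methoxymethoxy)phenyl]-5,7-bis(methoxymethoxy)-6-[2-(methoxymethoxy)ethyl]-8-(3-methylbut-2-en-1-yl)chroman-4-one | COc1cc(C2CC(=O)c3c(OCOC)c(CCOCOC)c(OCOC)c(CC=C(C)C)c3O2)ccc1OCOC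
F4 | step 11 | (2R,4R)-2-[3-methoxy-4-(methoxymethoxy)phenyl]-5,7-bis(methoxymethoxy)-6-[2-(methoxymethoxy)ethyl]-8-(3-methylbut-2-en-1-yl)chroman-4-ol | COc1cc([C@H]2C[C@@H](O)c3c(OCOC)c(CCOCOC)c(OCOC)c(CC=C(C)C)c3O2)ccc1OCOC
F0 | step 12 | none | none
F5 | step 14 | 1-({2-[(2S)-2-(3-methoxy-4-trimethylsilyloxyphenyl)-4-oxo-8-(3-methylbut-2-en-1-yl)-5,7-bis(trimethylsilyloxy)chroman-6-yl]ethoxy}methyl)-2-(pyridin-2-yl)pyridinium trifluoromethanesulfonate | COc1cc([C@@H]2CC(=O)c3c(O[Si](C)(C)C)c(CCOC[n+]4ccccc4-c4ccccn4)c(O[Si](C)(C)C)c(CC=C(C)C)c3O2)ccc1O[Si](C)(C)C.[O-]S(=O)(=O)C(F)(F)F
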